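**Plan**

1. Retrosynthesis: remove 16 benzyl ethers and 2 aryl bromides; cut B(C4)–C(C8) into an A–B thioether electrophile and a C–D nucleophile; cut A(C4)–B(C6) and C(C4)–D(C8); units B, C and D reduce to one benzylated 2,3-cis monomer 14.
2. In 14 the C3 carbinol is traced to a 3-ketone and ring C is opened at C2–C3, leaving an aldehyde (C3) and a redox-active ester on C2, both held on ring A through C4 and O1.
3. Enabling feature: C2 carries the ring oxygen O1 and catechol ring B, so a C2 radical is benzylic and α-oxygenated; C3 lies 1,6 to it through O1–C8a–C4a–C4 of ring A, so a carbene-bound ketyl-type radical at C3 can recombine with it and close pyran ring C.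
4. Forward: ring A (a phloroglucinol diether) is C-allylated by Claisen rearrangement, O1–C2 is made with ring B attached (Jocic–Reeve), ring C closes at C2–C3, then the units are joined C+D, A+B and AB+CD.
5. Stereochemistry: C2 and C3 of units B, C and D come from dynamic kinetic asymmetric hydrogenation of the racemic 3-ketone; unit A comes from (+)-catechin; each C4 centre comes from trans attack on a C4 cation (3-acetoxy participation for 4α in A, 3-OH/2-aryl bias for 4β in B and C).

Key step: step 7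

Remark: units B, C and D are the same 2,3-cis monomer, so one synthetic batch of 14 supplies all three; SMILES of 6–13 without stereodescriptors denote racemates.

**Route**

Step 1
Reactants: 1 3,5-bis(benzyloxy)phenol; 2 allyl bromide
Product: 3 1-(allyloxy)-3,5-bis(benzyloxy)benzene
Conditions: K2CO3, acetone, reflux
Reagents that add atoms: none
Why: Williamson etherification of the phenoxide with the allylic bromide under weak base should give clean O-allylation.

Step 2
Reactants: 3 1-(allyloxy)-3,5-bis(benzyloxy)benzene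
Product: 4 2-allyl-3,5-bis(benzyloxy)phenol
Conditions: PhNEt2, 190 °C
Reagents that add atoms: none
Why: The aromatic Claisen rearrangement ([3,3]-sigmatropic shift, then tautomerisation) should move the allyl group to one of the two equivalent ortho carbons, which becomes C4a bearing C4 and C3.

Step 3
Reactants: 5 3,4-bis(benzyloxy)benzaldehyde
Product: 6 1-[3,4-bis(benzyloxy)phenyl]-2,2,2-trichloroethanol (racemic)
Conditions: CHCl3, DBU, 0 °C to rt
Reagents that add atoms: chloroform ClC(Cl)Cl
Why: Base-mediated addition of the trichloromethyl anion to the aldehyde should give the trichloromethyl carbinol needed for a Jocic–Reeve reaction; its stereocentre is racemic and is erased later.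

Step 4
Reactants: 4 2-allyl-3,5-bis(benzyloxy)phenol; 6 1-[3,4-bis(benzyloxy)phenyl]-2,2,2-trichloroethanol
Product: 9 2-[2-allyl-3,5-bis(benzyloxy)phenoxy]-2-[3,4-bis(benzyloxy)phenyl]acetic acid (racemic), via dichloro-epoxide 7 (not isolated), via acid chloride 8 (not isolated)
Conditions: NaOH (powder), DME, 0 °C to rt; then aq HCl
Reagents that add atoms: sodium hydroxide [Na+].[OH-]
Why: In this Jocic–Reeve reaction (the Bargellini route to α-aryloxy acids) the alkoxide of 6 should close to the gem-dichloro-epoxide, the phenoxide of 4 should open it at the benzylic carbon and the acyl chloride should be hydrolysed, so that O1–C2 and a carboxyl handle on C2 are installed together (C2 racemic).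

Step 5
Reactants: 9 2-[2-allyl-3,5-bis(benzyloxy)phenoxy]-2-[3,4-bis(benzyloxy)phenyl]acetic acid
Product: 10 1,3-dioxoisoindolin-2-yl 2-[2-allyl-3,5-bis(benzyloxy)phenoxy]-2-[3,4-bis(benzyloxy)phenyl]acetate (racemic)
Conditions: N-hydroxyphthalimide, DIC, DMAP (cat.), CH2Cl2, rt
Reagents that add atoms: N-hydroxyphthalimide ON1C(=O)c2ccccc2C1=O
Why: Carbodiimide (Steglich-type) esterification should give the N-acyloxyphthalimide, the redox-active ester that later releases the C2 radical.

Step 6
Reactants: 10 1,3-dioxoisoindolin-2-yl 2-[2-allyl-3,5-bis(benzyloxy)phenoxy]-2-[3,4-bis(benzyloxy)phenyl]acetate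
Product: 12 1,3-dioxoisoindolin-2-yl 2-[3,5-bis(benzyloxy)-2-(2-oxoethyl)phenoxy]-2-[3,4-bis(benzyloxy)phenyl]acetate (racemic), via ozonide 11 (not isolated)
Conditions: O3, CH2Cl2, −78 °C (Sudan Red 7B end-point); PPh3, −78 °C to rt
Reagents that add atoms: ozone [O-][O+]=O
Why: Ozonolysis with reductive work-up should cleave the terminal alkene, which reacts with ozone much faster than the alkoxyarenes at −78 °C, to the arylacetaldehyde whose carbonyl carbon is C3.

Step 7
Reactants: 12 1,3-dioxoisoindolin-2-yl 2-[3,5-bis(benzyloxy)-2-(2-oxoethyl)phenoxy]-2-[3,4-bis(benzyloxy)phenyl]acetate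
Product: 13 5,7-bis(benzyloxy)-2-[3,4-bis(benzyloxy)phenyl]chroman-3-one (racemic)
Conditions: N-(2,6-diisopropylphenyl)thiazolium precatalyst (10 mol%), Cs2CO3 (20 mol%), DMSO (0.02 M), 60 °C, argon
Reagents that add atoms: none
Why: Proposed new method: the thiazolylidene should add to the aldehyde carbon C3 of 12, and the deprotonated Breslow intermediate should pass one electron to the N-acyloxyphthalimide, which loses phthalimide anion and CO2 to leave a C2 radical that is benzylic to ring B and α to O1; this radical should recombine with the persistent ketyl-type radical at C3, after which the carbene is expelled and the 3-ketone results. The closest known reaction type is the carbene-catalysed decarboxylative radical acylation of aliphatic aldehydes with redox-active esters to give ketones, known between two separate molecules; here both partners sit in one molecule and are 1,6-related through O1–C8a–C4a–C4. Ring C closes as a six-membered ring by radical–radical recombination at C2–C3 (formally a 6-exo closure onto the carbene-bound C3), with the rigid aryl ether tether holding the two centres close. The new stereocentre C2 is formed without control and needs none, because it is α to the new ketone and is equilibrated and fixed in step 8. The step needs chemoselectivity for electron transfer over base-induced aldol, acyl-transfer or ketene chemistry of the enolisable aldehyde and the active ester; the bulky N-aryl carbene, the merely catalytic carbonate and high dilution are chosen to secure it, and the phthalimide ester helper leaves in this same step.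

Step 8
Reactants: 13 5,7-bis(benzyloxy)-2-[3,4-bis(benzyloxy)phenyl]chroman-3-one
Product: 14 (2R,3R)-5,7-bis(benzyloxy)-2-[3,4-bis(benzyloxy)phenyl]chroman-3-ol (5,7,3',4'-tetra-O-benzyl-(−)-epicatechin)
Conditions: RuCl2[(R)-Xyl-SDP][(S,S)-DPEN] (0.5 mol%), KOtBu (20 mol%), H2 (50 atm), i-PrOH/toluene, rt
Reagents that add atoms: none
Why: Alkoxide-mediated enolisation toward C2 should racemise the ketone faster than it is reduced while the chiral ruthenium diphosphine/diamine hydride reduces one enantiomer from the face anti to the 2-aryl group (Noyori-type asymmetric hydrogenation with dynamic kinetic resolution of an α-aryl cyclic ketone), so that C2 (R) and C3 (R, cis) are set together; the catalyst enantiomer is assigned by analogy with the cis-selective reduction of 2-arylcycloalkanones.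

Step 9
Reactants: 14 5,7,3',4'-tetra-O-benzyl-(−)-epicatechin
Product: 15 5,7,3',4'-tetra-O-benzyl-4β-(2-ethoxyethoxy)-(−)-epicatechin (4-alkoxy group trans to the 3-hydroxyl and to the 2-aryl group)
Conditions: DDQ, 2-ethoxyethanol, CH2Cl2, rt
Reagents that add atoms: 2-ethoxyethanol CCOCCO
Why: DDQ should abstract hydride from the benzylic C4 activated by the 5,7-dioxygenated ring A and the alcohol should add to the cation trans to the 3-hydroxyl and 2-aryl groups (oxidative benzylic etherification), installing the leaving group for interflavan bond formation.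

Step 10
Reactants: 15 5,7,3',4'-tetra-O-benzyl-4β-(2-ethoxyethoxy)-(−)-epicatechin; 14 5,7,3',4'-tetra-O-benzyl-(−)-epicatechin
Product: 16 5,7,3',4'-tetra-O-benzyl-epicatechin-(4β→8)-5,7,3',4'-tetra-O-benzyl-epicatechin (protected C–D dimer, both 3-hydroxyls free)
Conditions: TMSOTf (cat.), CH2Cl2, −78 °C; 14 in excess
Reagents that add atoms: none
Why: Lewis-acid ionisation of the 4-alkoxy group should give the ring-A-stabilised C4 cation, which undergoes Friedel–Crafts alkylation at C8 of excess 14 (its most nucleophilic position) trans to the 3-hydroxyl and 2-aryl groups, setting the 4β centre of unit C.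

Step 11
Reactants: 15 5,7,3',4'-tetra-O-benzyl-4β-(2-ethoxyethoxy)-(−)-epicatechin
Product: 17 8-bromo-5,7,3',4'-tetra-O-benzyl-4β-(2-ethoxyethoxy)-(−)-epicatechin
Conditions: NBS, CH2Cl2, −40 °C
Reagents that add atoms: N-bromosuccinimide BrN1C(=O)CCC1=O
Why: Electrophilic aromatic bromination should occur at C8, which lies between O1 and the 7-benzyloxy group and is less hindered than C6, so that C8 of the future unit B is blocked.

Step 12
Reactants: 17 8-bromo-5,7,3',4'-tetra-O-benzyl-4β-(2-ethoxyethoxy)-(−)-epicatechin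
Product: 18 8-bromo-4β-(benzylthio)-5,7,3',4'-tetra-O-benzyl-(−)-epicatechin (thioether trans to the 3-hydroxyl)
Conditions: BnSH, BF3·OEt2 (0.5 equiv), CH2Cl2, −78 to −20 °C
Reagents that add atoms: benzyl mercaptan SCc1ccccc1
Why: Lewis-acid ionisation at C4 and capture of the cation by the thiol trans to the 3-hydroxyl (acetal-to-thioether exchange, as in thiolysis of proanthocyanidins) should give a leaving group that is inert to hard Lewis acids and can be triggered later by a thiophile.

Step 13
Reactants: 19 (+)-catechin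
Product: 20 (2R,3S)-5,7-bis(benzyloxy)-2-[3,4-bis(benzyloxy)phenyl]chroman-3-ol (5,7,3',4'-tetra-O-benzyl-(+)-catechin)
Conditions: BnBr, K2CO3, DMF, 0 °C to rt
Reagents that add atoms: benzyl bromide BrCc1ccccc1
Why: Williamson benzylation under carbonate should alkylate only the four acidic phenols and leave the secondary 3-hydroxyl free.

Step 14
Reactants: 20 5,7,3',4'-tetra-O-benzyl-(+)-catechin
Product: 21 5,7,3',4'-tetra-O-benzyl-4β-(2-ethoxyethoxy)-(+)-catechin (4-alkoxy group trans to the 2-aryl group and cis to the 3-hydroxyl)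
Conditions: DDQ, 2-ethoxyethanol, CH2Cl2, rt
Reagents that add atoms: 2-ethoxyethanol CCOCCO
Why: The same DDQ-mediated oxidative benzylic etherification as in step 9 should install the C4 leaving group of unit A; the configuration at C4 is lost again on ionisation.

Step 15
Reactants: 21 5,7,3',4'-tetra-O-benzyl-4β-(2-ethoxyethoxy)-(+)-catechin
Product: 22 3-O-acetyl-5,7,3',4'-tetra-O-benzyl-4β-(2-ethoxyethoxy)-(+)-catechin
Conditions: Ac2O, pyridine, DMAP (cat.), rt
Reagents that add atoms: acetic anhydride CC(=O)OC(C)=O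
Why: Acylation of the 3-hydroxyl should provide a participating ester that will steer the coming C4 substitution to the 3,4-trans product.

Step 16
Reactants: 22 3-O-acetyl-5,7,3',4'-tetra-O-benzyl-4β-(2-ethoxyethoxy)-(+)-catechin
Product: 23 3-O-acetyl-8-bromo-5,7,3',4'-tetra-O-benzyl-4β-(2-ethoxyethoxy)-(+)-catechin
Conditions: NBS, CH2Cl2, −40 °C
Reagents that add atoms: N-bromosuccinimide BrN1C(=O)CCC1=O
Why: Regioselective electrophilic bromination at C8 should cap the most nucleophilic position of the electrophile and so suppress its self-condensation.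

Step 17
Reactants: 23 3-O-acetyl-8-bromo-5,7,3',4'-tetra-O-benzyl-4β-(2-ethoxyethoxy)-(+)-catechin; 18 8-bromo-4β-(benzylthio)-5,7,3',4'-tetra-O-benzyl-(−)-epicatechin
Product: 24 [3-O-acetyl-8-bromo-5,7,3',4'-tetra-O-benzyl-catechin]-(4α→6)-[8-bromo-4β-(benzylthio)-5,7,3',4'-tetra-O-benzyl-epicatechin] (protected A–B dimer)
Conditions: TMSOTf (cat.), CH2Cl2, −78 to −40 °C; 18 in excess (recovered)
Reagents that add atoms: none
Why: The hard Lewis acid should ionise only the 2-ethoxyethoxy group of 23 (the thioether of 18 stays intact), the 3-acetoxy group should shield the β-face as an acetoxonium ion, and C6 of 18 (C8 blocked by bromine) should attack from the α-face in a Friedel–Crafts alkylation, setting the 4α (3,4-trans) centre and the 4→6 linkage.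

Step 18
Reactants: 24 protected A–B dimer; 16 protected C–D dimer
Product: 25 protected tetramer
Conditions: AgBF4, THF, 0 °C; 16 in slight excess
Reagents that add atoms: none
Why: The thiophilic silver salt should abstract benzylthiolate from C4 of the lower unit of 24, and the cation should be captured by C8 of the upper unit of 16 (the most nucleophilic and least hindered position) trans to the 3-hydroxyl and 2-aryl groups (thioether-activated Friedel–Crafts interflavan coupling), setting the 4β centre of unit B.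

Step 19
Reactants: 25 protected tetramer
Product: 26 the 3-O-deacetylated protected tetramer (four free 3-hydroxyls, sixteen benzyl ethers, two aryl bromides)
Conditions: NaOMe (cat.), MeOH/THF, rt
Reagents that add atoms: none
Why: Methoxide-catalysed transesterification (Zemplén conditions) should remove the single acetate without touching benzyl ethers, aryl bromides or interflavan bonds.

Step 20
Reactants: 26 deacetylated protected tetramer
Product: 27 CNP0228086.1
Conditions: H2 (1 atm), Pd(OH)2/C, Et3N, THF/MeOH/H2O, rt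
Reagents that add atoms: none
Why: Palladium-catalysed hydrogenolysis should cleave all sixteen benzyl ethers and hydrodebrominate both capped C8 positions in one operation, with the amine taking up HBr so that the acid-labile interflavan bonds survive.

**Compound list**

1 | 3,5-bis(benzyloxy)phenol | Oc1cc(OCc2ccccc2)cc(OCc2ccccc2)c1 | starting material
2 | allyl bromide | C=CCBr | starting material
3 | 1-(allyloxy)-3,5-bis(benzyloxy)benzene | C=CCOc1cc(OCc2ccccc2)cc(OCc2ccccc2)c1 | intermediate
4 | 2-allyl-3,5-bis(benzyloxy)phenol | C=CCc1c(O)cc(OCc2ccccc2)cc1OCc1ccccc1 | intermediate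
5 | 3,4-bis(benzyloxy)benzaldehyde | O=Cc1ccc(OCc2ccccc2)c(OCc2ccccc2)c1 | starting material
6 | 1-[3,4-bis(benzyloxy)phenyl]-2,2,2-trichloroethanol (racemic) | OC(c1ccc(OCc2ccccc2)c(OCc2ccccc2)c1)C(Cl)(Cl)Cl | intermediate
7 | 3-[3,4-bis(benzyloxy)phenyl]-2,2-dichlorooxirane (racemic, not isolated) | ClC1(Cl)OC1c1ccc(OCc2ccccc2)c(OCc2ccccc2)c1 | intermediate
8 | 2-[2-allyl-3,5-bis(benzyloxy)phenoxy]-2-[3,4-bis(benzyloxy)phenyl]acetyl chloride (racemic, not isolated) | O=C(Cl)C(Oc1cc(OCc2ccccc2)cc(OCc2ccccc2)c1CC=C)c1ccc(OCc2ccccc2)c(OCc2ccccc2)c1 | intermediate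
9 | 2-[2-allyl-3,5-bis(benzyloxy)phenoxy]-2-[3,4-bis(benzyloxy)phenyl]acetic acid (racemic) | OC(=O)C(Oc1cc(OCc2ccccc2)cc(OCc2ccccc2)c1CC=C)c1ccc(OCc2ccccc2)c(OCc2ccccc2)c1 | intermediate
10 | 1,3-dioxoisoindolin-2-yl 2-[2-allyl-3,5-bis(benzyloxy)phenoxy]-2-[3,4-bis(benzyloxy)phenyl]acetate (racemic) | O=C(ON1C(=O)c2ccccc2C1=O)C(Oc1cc(OCc2ccccc2)cc(OCc2ccccc2)c1CC=C)c1ccc(OCc2ccccc2)c(OCc2ccccc2)c1 | intermediate
11 | 1,2,4-trioxolane (secondary ozonide) of 10 (not isolated) | O=C(ON1C(=O)c2ccccc2C1=O)C(Oc1cc(OCc2ccccc2)cc(OCc2ccccc2)c1CC1OCOO1)c1ccc(OCc2ccccc2)c(OCc2ccccc2)c1 | intermediate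
12 | 1,3-dioxoisoindolin-2-yl 2-[3,5-bis(benzyloxy)-2-(2-oxoethyl)phenoxy]-2-[3,4-bis(benzyloxy)phenyl]acetate (racemic) | O=C(ON1C(=O)c2ccccc2C1=O)C(Oc1cc(OCc2ccccc2)cc(OCc2ccccc2)c1CC=O)c1ccc(OCc2ccccc2)c(OCc2ccccc2)c1 | intermediate
13 | 5,7-bis(benzyloxy)-2-[3,4-bis(benzyloxy)phenyl]chroman-3-one (racemic) | O=C1Cc2c(OCc3ccccc3)cc(OCc3ccccc3)cc2OC1c1ccc(OCc2ccccc2)c(OCc2ccccc2)c1 | intermediate
14 | (2R,3R)-5,7-bis(benzyloxy)-2-[3,4-bis(benzyloxy)phenyl]chroman-3-ol (tetra-O-benzyl-(−)-epicatechin) | c1ccccc1COc1cc(OCc2ccccc2)c2c(c1)O[C@H](c1ccc(OCc3ccccc3)c(OCc3ccccc3)c1)[C@H](O)C2 | intermediate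
15 | tetra-O-benzyl-4β-(2-ethoxyethoxy)-(−)-epicatechin (3,4-trans) | c1ccccc1COc1cc(OCc2ccccc2)c2c(c1)O[C@H](c1ccc(OCc3ccccc3)c(OCc3ccccc3)c1)[C@H](O)[C@H]2OCCOCC | intermediate
16 | tetra-O-benzyl-epicatechin-(4β→8)-tetra-O-benzyl-epicatechin (C–D dimer) | c1ccccc1COc1cc(OCc2ccccc2)c2c(c1)O[C@H](c1ccc(OCc3ccccc3)c(OCc3ccccc3)c1)[C@H](O)[C@H]2c1c(OCc2ccccc2)cc(OCc2ccccc2)c2c1O[C@H](c1ccc(OCc3ccccc3)c(OCc3ccccc3)c1)[C@H](O)C2 | intermediate
17 | 8-bromo-tetra-O-benzyl-4β-(2-ethoxyethoxy)-(−)-epicatechin | c1ccccc1COc1cc(OCc2ccccc2)c2c(c1Br)O[C@H](c1ccc(OCc3ccccc3)c(OCc3ccccc3)c1)[C@H](O)[C@H]2OCCOCC | intermediate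
18 | 8-bromo-4β-(benzylthio)-tetra-O-benzyl-(−)-epicatechin | c1ccccc1COc1cc(OCc2ccccc2)c2c(c1Br)O[C@H](c1ccc(OCc3ccccc3)c(OCc3ccccc3)c1)[C@H](O)[C@H]2SCc1ccccc1 | intermediate
19 | (+)-catechin | Oc1cc(O)c2c(c1)O[C@H](c1ccc(O)c(O)c1)[C@@H](O)C2 | starting material
20 | (2R,3S)-5,7-bis(benzyloxy)-2-[3,4-bis(benzyloxy)phenyl]chroman-3-ol (tetra-O-benzyl-(+)-catechin) | c1ccccc1COc1cc(OCc2ccccc2)c2c(c1)O[C@H](c1ccc(OCc3ccccc3)c(OCc3ccccc3)c1)[C@@H](O)C2 | intermediate
21 | tetra-O-benzyl-4β-(2-ethoxyethoxy)-(+)-catechin (2,4-trans, 3,4-cis) | c1ccccc1COc1cc(OCc2ccccc2)c2c(c1)O[C@H](c1ccc(OCc3ccccc3)c(OCc3ccccc3)c1)[C@@H](O)[C@H]2OCCOCC | intermediate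
22 | 3-O-acetyl-tetra-O-benzyl-4β-(2-ethoxyethoxy)-(+)-catechin | c1ccccc1COc1cc(OCc2ccccc2)c2c(c1)O[C@H](c1ccc(OCc3ccccc3)c(OCc3ccccc3)c1)[C@@H](OC(C)=O)[C@H]2OCCOCC | intermediate
23 | 3-O-acetyl-8-bromo-tetra-O-benzyl-4β-(2-ethoxyethoxy)-(+)-catechin | c1ccccc1COc1cc(OCc2ccccc2)c2c(c1Br)O[C@H](c1ccc(OCc3ccccc3)c(OCc3ccccc3)c1)[C@@H](OC(C)=O)[C@H]2OCCOCC | intermediate
24 | protected A–B dimer: 3-O-acetyl-8-bromo-catechin-(4α→6)-8-bromo-4β-(benzylthio)-epicatechin, octa-O-benzyl | c1ccccc1COc1cc(OCc2ccccc2)c2c(c1Br)O[C@H](c1ccc(OCc3ccccc3)c(OCc3ccccc3)c1)[C@@H](OC(C)=O)[C@@H]2c1c(OCc2ccccc2)c(Br)c2c(c1OCc4ccccc4)[C@H](SCc1ccccc1)[C@@H](O)[C@@H](c1ccc(OCc3ccccc3)c(OCc3ccccc3)c1)O2 | intermediate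
25 | protected tetramer (A 3-O-acetyl, A and B 8-bromo, hexadeca-O-benzyl) | c1ccccc1COc1cc(OCc2ccccc2)c2c(c1Br)O[C@H](c1ccc(OCc3ccccc3)c(OCc3ccccc3)c1)[C@@H](OC(C)=O)[C@@H]2c1c(OCc2ccccc2)c(Br)c2c(c1OCc4ccccc4)[C@H](c1c(OCc3ccccc3)cc(OCc3ccccc3)c3c1O[C@H](c1ccc(OCc4ccccc4)c(OCc4ccccc4)c1)[C@H](O)[C@H]3c1c(OCc3ccccc3)cc(OCc3ccccc3)c3c1O[C@H](c1ccc(OCc4ccccc4)c(OCc4ccccc4)c1)[C@H](O)C3)[C@@H](O)[C@@H](c1ccc(OCc3ccccc3)c(OCc3ccccc3)c1)O2 | intermediate
26 | deacetylated protected tetramer | c1ccccc1COc1cc(OCc2ccccc2)c2c(c1Br)O[C@H](c1ccc(OCc3ccccc3)c(OCc3ccccc3)c1)[C@@H](O)[C@@H]2c1c(OCc2ccccc2)c(Br)c2c(c1OCc4ccccc4)[C@H](c1c(OCc3ccccc3)cc(OCc3ccccc3)c3c1O[C@H](c1ccc(OCc4ccccc4)c(OCc4ccccc4)c1)[C@H](O)[C@H]3c1c(OCc3ccccc3)cc(OCc3ccccc3)c3c1O[C@H](c1ccc(OCc4ccccc4)c(OCc4ccccc4)c1)[C@H](O)C3)[C@@H](O)[C@@H](c1ccc(OCc3ccccc3)c(OCc3ccccc3)c1)O2 | intermediate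
27 | CNP0228086.1 | Oc1cc(O)c2c(c1)O[C@H](c1ccc(O)c(O)c1)[C@@H](O)[C@@H]2c1c(O)cc2c(c1O)[C@H](c1c(O)cc(O)c3c1O[C@H](c1ccc(O)c(O)c1)[C@H](O)[C@H]3c1c(O)cc(O)c3c1O[C@H](c1ccc(O)c(O)c1)[C@H](O)C3)[C@@H](O)[C@@H](c1ccc(O)c(O)c1)O2 | target

**Step count and risks**

Total step count: 20. Longest linear sequence: 14 steps (1, 2, 4, 5, 6, 7, 8, 9, 11, 12, 17, 18, 19, 20).

Steps most likely to fail:

1. Step 7. Base-induced enolisation of the arylacetaldehyde, followed by aldol or intramolecular acyl transfer to the active ester, or ketene formation from the active ester, may outrun single-electron transfer, so that ring C does not close. The fallback uses the chiral pool and sets out from 20: oxidation of the 3-hydroxyl with Dess–Martin periodinane (CH2Cl2, rt) should give (2R)-5,7-bis(benzyloxy)-2-[3,4-bis(benzyloxy)phenyl]chroman-3-one F1, and reduction with L-Selectride (THF, −78 °C, hydride anti to the 2-aryl group) should give the 2,3-cis alcohol. This fallback bypasses steps 7 and 8 and comes back to the route at 14.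

2. Step 8. Racemisation at C2 may be slow relative to reduction, or facial discrimination by the catalyst may be poor or of the opposite sense, which would give the cis alcohol in low enantiomeric purity. The fallback is a classical resolution and sets out from 13: L-Selectride reduction should give racemic cis-5,7-bis(benzyloxy)-2-[3,4-bis(benzyloxy)phenyl]chroman-3-ol F2. Esterification with (S)-2-methoxy-2-phenylacetic acid (DCC, DMAP) and chromatographic separation of the diastereomers should give the (S)-2-methoxy-2-phenylacetate of the (2R,3R)-alcohol F3, and saponification (LiOH, THF/H2O) comes back to the route at 14.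

3. Step 18. Attack at the C6 positions of 16, self-condensation of 24 through C6 of its upper unit, and acid-induced scission of the 4→6 bond by the acid released may all erode the union of the two dimers. The fallback extends the chain one unit at a time and sets out from 24 (with 15). AgBF4 buffered with 2,6-di-tert-butyl-4-methylpyridine should couple 24 with an excess of monomer 15, whose 2-ethoxyethoxy group is not addressed by the thiophile, to give the protected A–B–C trimer bearing a 4β-(2-ethoxyethoxy) group on unit C F4. TMSOTf (cat., CH2Cl2, −78 °C) should then ionise that group in the presence of excess 14, and the fallback comes back to the route at 25.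

**Further compounds**

F1 | step 7 | (2R)-5,7-bis(benzyloxy)-2-[3,4-bis(benzyloxy)phenyl]chroman-3-one | c1ccccc1COc1cc(OCc2ccccc2)c2c(c1)O[C@H](c1ccc(OCc3ccccc3)c(OCc3ccccc3)c1)C(=O)C2
F2 | step 8 | racemic cis-5,7-bis(benzyloxy)-2-[3,4-bis(benzyloxy)phenyl]chroman-3-ol (both enantiomers) | c1ccccc1COc1cc(OCc2ccccc2)c2c(c1)O[C@H](c1ccc(OCc3ccccc3)c(OCc3ccccc3)c1)[C@H](O)C2.c1ccccc1COc1cc(OCc2ccccc2)c2c(c1)O[C@@H](c1ccc(OCc3ccccc3)c(OCc3ccccc3)c1)[C@@H](O)C2
F3 | step 8 | (2R,3R)-5,7-bis(benzyloxy)-2-[3,4-bis(benzyloxy)phenyl]chroman-3-yl (S)-2-methoxy-2-phenylacetate | c1ccccc1COc1cc(OCc2ccccc2)c2c(c1)O[C@H](c1ccc(OCc3ccccc3)c(OCc3ccccc3)c1)[C@H](OC(=O)[C@@H](OC)c1ccccc1)C2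
F4 | step 18 | protected A–B–C trimer: 3-O-acetyl-8-bromo-catechin-(4α→6)-8-bromo-epicatechin-(4β→8)-4β-(2-ethoxyethoxy)-epicatechin, dodeca-O-benzyl | c1ccccc1COc1cc(OCc2ccccc2)c2c(c1Br)O[C@H](c1ccc(OCc3ccccc3)c(OCc3ccccc3)c1)[C@@H](OC(C)=O)[C@@H]2c1c(OCc2ccccc2)c(Br)c2c(c1OCc4ccccc4)[C@H](c1c(OCc3ccccc3)cc(OCc3ccccc3)c3c1O[C@H](c1ccc(OCc4ccccc4)c(OCc4ccccc4)c1)[C@H](O)[C@H]3OCCOCC)[C@@H](O)[C@@H](c1ccc(OCc3ccccc3)c(OCc3ccccc3)c1)O2
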